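- Amounts come first: the flask holds 0.020 M of electrophile against 0.0260 M of nucleophile, so electrophile is the limiting reagent. Taking the coupling as one for one, the quantity to carry is 0.00600 M: the nucleophile margin, the charge of nucleophile minus the charge of electrophile. It is the unused nucleophile, free and protonated together, at full conversion of the electrophile.

| flask | electrophile | nucleophile | free base | remark | time |
|---|---|---|---|---|---|
| Sunday's | 0.020 M | 0.026 M | 0.022 M | the very flask that is asked about, followed so far |  |
| Friday's | 0.030 M | 0.026 M | 0.022 M | run made earlier |  |
| flask | 0.020 M | 0.0260 M | 0.0220 M |  | 5.0 min |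

| run | time / s | electrophile / % | target / % |
|---|---|---|---|
| Sunday's | 15.0 | 29 | 48 |
| Sunday's | 30.0 | 22 | 43 |
| Sunday's | 50.0 | 19 | 36 |
| Sunday's | 60.0 | 17 | 33 |
| Sunday's | 80.0 | 14 | 25 |
| Sunday's | 90.0 | 17 | 28 |
| Sunday's | 120 | 10 | 22 |
| Friday's | 10.0 | 44 | 36 |
| Friday's | 15.0 | 36 | 37 |
| Friday's | 20.0 | 39 | 36 |
| Friday's | 30.0 | 36 | 34 |
| Friday's | 50.0 | 31 | 30 |
| Friday's | 80.0 | 26 | 30 |
| Friday's | 120 | 26 | 25 |

(each reading ± 1.5 percentage points)

- the analysis behind the earlier runs scatters by 1.5 percentage points, standard deviation
- a reading or a percentage of target counts all its forms, free or not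
- a reading of electrophile is of its free form alone
- the earlier runs do not show how much of nucleophile is bound; that part of a forecast is a guess

1. part of the electrophile that has reacted at 5.0 min
2. share of the unused nucleophile that is free and not bound as protonated nucleophile, at 5.0 min

- Electrophile: by hand, raising it to the charge of Friday's flask turns the margin negative, leaving 0.00400 M of electrophile, or 13.3% of Friday's charge, without a partner. The readings lean the same way: at 120 s, Friday's flask shows 26% electrophile, more than the 10% in Sunday's flask.
- Nucleophile: by hand, each addition goes straight onto the margin, but both runs hold the same charge, so they show nothing of this.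
- Free base: it does not enter the margin, and both runs hold this charge as well.
- Time: the early end of Sunday's flask is quick, with 29% electrophile at 15.0 s, and at the far end, at full conversion, the unused nucleophile stands at the margin. The tail joins them: from 17% at 60.0 s to 10% at 120 s reads as 0.00884 s⁻¹.
- Carried to 5.0 min, that rate leaves 2.04%, so this reckoning commits to 98.0% reacted, and unused nucleophile near 0.00641 M. The runs do not show how much of that is free, so no figure is offered for the free share.
- The forecast gives 96% reacted (92% to 98.5%), lower than this reckoning, and a free share of 15% (4% to 40%), saying of the latter “This is a guess”.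

- The flask gives 98.8% reacted and a free share of 38.4%, and electrophile runs out first, with 1.16% left at 5.00 min.

    electrophile + nucleophile → acid set free + target (k = 8.40 L mol⁻¹ s⁻¹)
    nucleophile + acid set free ⇌ protonated nucleophile, settled at all times (K = 6500 L mol⁻¹)
    acid set free + free base ⇌ salt of the base, settled at all times (K = 110 L mol⁻¹)
    acid set free → by-product carried off (k = 0.0830 s⁻¹)
    electrophile + target ⇌ idle adduct, settled at all times (K = 55.0 L mol⁻¹)
    free base + target → over-reaction product (k = 1.50 L mol⁻¹ s⁻¹)

- Free nucleophile, 9.25% of its charge, and protonated nucleophile, 0.00385 M, make 0.00626 M in this flask, which is the margin plus the electrophile still uncoupled, free or held in idle adduct, 0.00626 M. With 0.044 M of nucleophile the margin becomes 0.0240 M, and that neighbour flask, its electrophile at 0%, holds 0.0240 M of free and protonated nucleophile at 5.00 min.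

The runs come from a simulation for substances that don't exist; the scatter is artificial.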